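(Readings and results come from a simulation for an exercise; the scatter is artificial.)

The easy step is to read a half-life off the maple run, after setting out the flasks and the questions.

| flask | starting material | reagent | protic impurity | temperature | remark | time |
|---|---|---|---|---|---|---|
| maple | 0.80 M | 0.80 M | 0.24 M | 60 °C | run made earlier |  |
| north | 0.80 M | 1.60 M | 0.240 M |  | at 60 °C until 1.5 h, from then on at 80 °C | 8.0 h |
| north-west | 0.80 M | 1.60 M | 0.240 M |  | at 60 °C throughout | 4.0 h |

maple run (percent of the starting material charged)

| time / min | product / % | starting material / % |
|---|---|---|
| 12.0 | 5 | 93 |
| 30.0 | 6 | 92 |
| 60.0 | 13 | 82 |
| 90.0 | 16 | 74 |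

(each reading ± 1.5 percentage points)

* which of the two ends with the higher amount of product, in percent of the starting material charged ("neither" if they lie within 2 percentage points) (north / north-west / neither)
* product at the end, in percent of the starting material charged, north
* product at the end, in percent of the starting material charged, north-west

- amounts and yields of product count crystals too
- given per volume of solution although it is solid: crystals
- the numbers in the tables scatter by 1.5 percentage points (one standard deviation)
- what may be going on: reagent + intermediate B <-> intermediate C; crystals <-> product; starting material -> product; starting material + reagent <-> intermediate A; starting material + reagent -> intermediate B; starting material + protic impurity -> quenched substrate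
- the earlier runs do not show what temperature does; that part of a forecast is a guess

At 90.0 min in maple, 74 % of the starting material remains. Treated as a pseudo-first-order loss, this reading gives a rate constant k = 0.201 /h and a half-life of 3.45 h. Product at that reading is 16 %, so the selectivity S, product formed per starting material lost, is 0.615. That splits k into 0.124 /h towards product and 0.0772 /h towards side species.

With these values, north-west spends 1.16 half-lives and reaches 34.0 % product. The weak link is the reagent, charged at twice the maple level. The listed step to product takes no reagent, whereas the steps to intermediates A and B do. This reckoning therefore keeps the constant towards product and scales the whole side constant with the reagent, to 0.154 /h. The total is 0.278 /h, so H, the half-life of starting material at this reagent charge, is 2.49 h, and the new selectivity S′ is 0.444.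

North-west then gives 29.8 % product. North, at 8.0 h, has 3.21 half-lives even if counted at 60 °C. Guessing that heat speeds every step alike, its conversion is taken as complete, and its product is S′, or 44.4 %.

The forecast says north, with 48 % for north and 30 % for north-west, holding that “Doubling reagent should therefore not speed product formation”. Its north stands above this reckoning.

The simulation gives north, with 55.2 % in north and 29.4 % in north-west.

    reagent + intermediate B ⇌ intermediate C (K = 0.560 /M, k = 5.60 × 10⁻⁴ /M/min, Ea = 96.0 kJ/mol, ΔH = 10.0 kJ/mol)
    crystals ⇌ product, rate k2*(cs2 - [product]) while solid is left; crystals form when [product] > cs2 (solubility = 0.530 M, k = 0.0160 /min)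
    starting material → product (k = 0.00190 /min, Ea = 109 kJ/mol)
    starting material + reagent ⇌ intermediate A (K = 4.60 /M, k = 2.70 × 10⁻⁴ /M/min, Ea = 104 kJ/mol, ΔH = −13.0 kJ/mol)
    starting material + reagent → intermediate B (k = 7.30 × 10⁻⁴ /M/min, Ea = 101 kJ/mol)
    starting material + protic impurity → quenched substrate (k = 0.00260 /M/min, Ea = 74.0 kJ/mol)
    (constants at 60 °C)

In north-west, H leaves 32.8 % starting material against 39.2 % found. In the same flask read at 1.0 h, it leaves 75.7 % against 78.4 %, and gives 10.8 % product against 10.1 %. Counted in H at 60 °C for its whole time, north gives 39.6 %, and the same flask held there reaches 41.2 %. North-west on the temperature programme of north reaches 54.0 % at its own 4.0 h, against 29.4 %, whereas at 60 °C for 8.0 h it reaches 41.2 %. Of the two differences between the flasks, the programme is therefore the larger single effect, worth 25 percentage points.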